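**Plan**

- Retrosynthesis: the C5 hydroxyl is masked as a methyl ether, and ring B (the pyranone) is cut at C4a–C4, C4–C3 and O1–C2 into iodoresorcinol 6, carbon monoxide 13 and tritriacont-1-yne 12.
- Enabling feature: the C8 methyl sits between the oxygenated C7 and C8a, so ring A maps onto mirror-symmetric 5-methoxy-2-methylresorcinol 5. Its two ring C–H positions are equivalent, and each is flanked by the methoxy group (future C5) and a hydroxyl next to the methyl (future O1).
- Further cuts: the aryl–CH3 bond of 5 (lithiation between two acetal ethers of 5-methoxyresorcinol 1) and the C3–C4 bond of the alkyne (1-iodotriacontane 8 plus lithiated 1-(trimethylsilyl)propyne 9).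
- Forward order: ring A is bought and receives the methyl group and the iodine; the C33 alkyne is built from 1-triacontanol; ring B is closed and the chain attached in one three-component carbonylative annulation; BCl3 then frees the C5 hydroxyl.
- Stereochemistry: the target has no stereocentre and no stereogenic double bond, so nothing has to be set.

Key step: step 8

Remark: the C2 side chain is read as unbranched hentriacontyl (31 carbons), so the alkyne partner is tritriacont-1-yne (33 carbons). Chromone numbering (O1 to C8a) is used; ring A is the benzene ring and ring B the pyranone ring.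

**Route**

Step 1
Reactants: 1 5-methoxyresorcinol
Product: 2 1-methoxy-3,5-bis(methoxymethoxy)benzene
Conditions: NaH, MOMCl, DMF, 0 °C to rt
Reagents that add atoms: chloromethyl methyl ether, COCCl
Why: Williamson-type O-alkylation of the bis-phenoxide by the hard electrophile MOMCl should cap both hydroxyls as acetals, which are inert to alkyllithiums and are the strong directing groups that step 2 needs.

Step 2
Reactants: 2 1-methoxy-3,5-bis(methoxymethoxy)benzene
Product: 4 5-methoxy-1,3-bis(methoxymethoxy)-2-methylbenzene, via aryllithium 3 (not isolated)
Conditions: n-BuLi, TMEDA, THF, 0 °C; then MeI, −78 °C to rt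
Reagents that add atoms: iodomethane, CI
Why: Directed ortho-metalation should take place at the ring C–H flanked by the two methoxymethoxy groups, the most acidic and best-chelated site (a methoxymethoxy group outranks methoxy as a director), and SN2 methylation of aryllithium 3 by iodomethane then places the future C8 methyl on the symmetry axis.

Step 3
Reactants: 4 5-methoxy-1,3-bis(methoxymethoxy)-2-methylbenzene
Product: 5 5-methoxy-2-methylbenzene-1,3-diol
Conditions: HCl (3 M aq.), MeOH, 50 °C
Reagents that add atoms: none
Why: Acid-catalysed acetal cleavage in methanol, which traps the methoxymethyl cation as dimethoxymethane, should free both phenols while the aryl methyl ether is inert to dilute acid.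

Step 4
Reactants: 5 5-methoxy-2-methylbenzene-1,3-diol
Product: 6 4-iodo-5-methoxy-2-methylbenzene-1,3-diol
Conditions: I2 (1.0 equiv), NaHCO3, THF/H2O, 0 °C
Reagents that add atoms: iodine, II
Why: Electrophilic aromatic iodination of a strongly activated resorcinol, in which the two ring C–H positions are symmetry-equivalent, should with one equivalent of iodine at 0 °C give a single mono-iodide whose iodine lies between the methoxy group and a hydroxyl.

Step 5
Reactants: 7 1-triacontanol
Product: 8 1-iodotriacontane
Conditions: I2, PPh3, imidazole, toluene, 60 °C
Reagents that add atoms: iodine, II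
Why: Appel iodination, in which the alkoxyphosphonium ion of the primary alcohol is displaced by iodide in an SN2 reaction, is dependable for long unbranched alcohols once they are held in solution in warm toluene.

Step 6
Reactants: 8 1-iodotriacontane; 9 1-(trimethylsilyl)propyne
Product: 11 trimethyl(tritriacont-1-yn-1-yl)silane, via lithiated silylpropyne 10 (not isolated)
Conditions: 9, n-BuLi, THF, −78 °C; then 8 in THF, DMPU, −78 °C to rt
Reagents that add atoms: none
Why: Propargylic lithiation of the silylpropyne and SN2 alkylation of lithiated species 10 by the primary iodide should add the three missing carbons, the bulky silyl group directing attack to the propargylic rather than the allenic terminus.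

Step 7
Reactants: 11 trimethyl(tritriacont-1-yn-1-yl)silane
Product: 12 tritriacont-1-yne
Conditions: K2CO3 (cat.), MeOH/THF, 40 °C
Reagents that add atoms: none
Why: Base-catalysed protodesilylation, in which methoxide attacks silicon and the C(sp)–Si bond is cleaved, should unmask the terminal alkyne without touching the saturated chain.

Step 8
Reactants: 6 4-iodo-5-methoxy-2-methylbenzene-1,3-diol; 12 tritriacont-1-yne; 13 carbon monoxide
Product: 16 2-hentriacontyl-7-hydroxy-5-methoxy-8-methyl-4H-chromen-4-one, via aryl ynone 14 (not isolated), via enaminone 15 (not isolated)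
Conditions: PdCl2(PPh3)2 (5 mol%), CO (20 atm), Et2NH/toluene, 110 °C
Reagents that add atoms: none
Why: Zerovalent palladium formed in situ from PdCl2(PPh3)2 should insert into the C–I bond of 6, CO insertion then gives an aroyl complex of divalent palladium, and amine-assisted alkynyl transfer from 12 followed by reductive elimination forms C4a–C4 and C4–C3 in ynone 14 (a copper-free carbonylative Sonogashira coupling). Diethylamine adds to the ynone to give enaminone 15, and the ortho phenol displaces the amine at the β-carbon, forming O1–C2 in a 6-endo addition–elimination that closes ring B. The closest known reaction type is the palladium-catalysed carbonylative annulation of ortho-iodophenols with terminal alkynes to 2-substituted chromones. No stereocentre is created. The step needs 6-endo rather than 5-exo closure (chromone, not aurone), which the enaminone pathway in the secondary amine secures. It also needs O1 to end up beside C8, which the substrate fixes because the only hydroxyl ortho to iodine in 6 is the one next to the methyl group, the other ortho position carrying the methyl ether and the second hydroxyl being para and out of reach.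

Step 9
Reactants: 16 2-hentriacontyl-7-hydroxy-5-methoxy-8-methyl-4H-chromen-4-one
Product: 17 2-hentriacontyl-5,7-dihydroxy-8-methyl-4H-chromen-4-one
Conditions: BCl3 (1 M in CH2Cl2, 3 equiv), CH2Cl2, 0 °C to rt; then H2O
Reagents that add atoms: none
Why: Chelation-assisted Lewis acid ether cleavage, in which BCl3 binds between the C4 carbonyl and the peri C5 methoxy oxygen and chloride removes the methyl group by SN2, is the standard selective demethylation of 5-methoxychromones and should leave the pyranone ring and the alkyl chain intact.

**Compound list**

1 | 5-methoxyresorcinol (5-methoxybenzene-1,3-diol) | COc1cc(O)cc(O)c1 | starting material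
2 | 1-methoxy-3,5-bis(methoxymethoxy)benzene | COCOc1cc(OC)cc(OCOC)c1 | intermediate
3 | [4-methoxy-2,6-bis(methoxymethoxy)phenyl]lithium | [Li]c1c(OCOC)cc(OC)cc1OCOC | intermediate
4 | 5-methoxy-1,3-bis(methoxymethoxy)-2-methylbenzene | Cc1c(OCOC)cc(OC)cc1OCOC | intermediate
5 | 5-methoxy-2-methylbenzene-1,3-diol | COc1cc(O)c(C)c(O)c1 | intermediate
6 | 4-iodo-5-methoxy-2-methylbenzene-1,3-diol | COc1cc(O)c(C)c(O)c1I | intermediate
7 | 1-triacontanol (triacontan-1-ol) | CCCCCCCCCCCCCCCCCCCCCCCCCCCCCCO | starting material
8 | 1-iodotriacontane | CCCCCCCCCCCCCCCCCCCCCCCCCCCCCCI | intermediate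
9 | 1-(trimethylsilyl)propyne | CC#C[Si](C)(C)C | starting material
10 | [3-(trimethylsilyl)prop-2-yn-1-yl]lithium | [Li]CC#C[Si](C)(C)C | intermediate
11 | trimethyl(tritriacont-1-yn-1-yl)silane | CCCCCCCCCCCCCCCCCCCCCCCCCCCCCCCC#C[Si](C)(C)C | intermediate
12 | tritriacont-1-yne | CCCCCCCCCCCCCCCCCCCCCCCCCCCCCCCC#C | intermediate
13 | carbon monoxide | [C-]#[O+] | starting material
14 | 1-(2,4-dihydroxy-6-methoxy-3-methylphenyl)tetratriacont-2-yn-1-one | CCCCCCCCCCCCCCCCCCCCCCCCCCCCCCCC#CC(=O)c1c(OC)cc(O)c(C)c1O | intermediate
15 | (E)-3-(diethylamino)-1-(2,4-dihydroxy-6-methoxy-3-methylphenyl)tetratriacont-2-en-1-one | CCN(CC)/C(=C/C(=O)c1c(OC)cc(O)c(C)c1O)CCCCCCCCCCCCCCCCCCCCCCCCCCCCCCC | intermediate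
16 | 2-hentriacontyl-7-hydroxy-5-methoxy-8-methyl-4H-chromen-4-one | CCCCCCCCCCCCCCCCCCCCCCCCCCCCCCCc1cc(=O)c2c(OC)cc(O)c(C)c2o1 | intermediate
17 | 2-hentriacontyl-5,7-dihydroxy-8-methyl-4H-chromen-4-one (CNP0154031.0) | CCCCCCCCCCCCCCCCCCCCCCCCCCCCCCCc1cc(=O)c2c(O)cc(O)c(C)c2o1 | target

**Totals**

Total step count: 9.
Longest linear sequence: 6 steps (steps 1, 2, 3, 4, 8, 9 from compound 1). The alkyne arm (steps 5, 6, 7 from compound 7) joins at step 8.

**Steps most likely to fail**

1. Step 8. Oxidative addition into the doubly ortho-substituted, very electron-rich C–I bond may be slow, so that hydrodeiodination competes. The aroylpalladium intermediate may be intercepted by diethylamine (aminocarbonylation) before alkynyl transfer. The waxy alkyne may stay poorly dissolved under CO pressure. The fallback sets out from 4 and 12, builds the same ynone without CO and closes ring B by the same amine-mediated O1–C2 closure. Lithiation of 4 (n-BuLi, TMEDA, THF, 0 °C) at either of its two equivalent ring positions should give [6-methoxy-2,4-bis(methoxymethoxy)-3-methylphenyl]lithium F1, and a DMF quench should give 6-methoxy-2,4-bis(methoxymethoxy)-3-methylbenzaldehyde F2. Deprotonation of 12 with n-BuLi in THF gives (tritriacont-1-yn-1-yl)lithium F3, which should add to F2 to give 1-[6-methoxy-2,4-bis(methoxymethoxy)-3-methylphenyl]tetratriacont-2-yn-1-ol F4 (racemate; the carbinol centre is removed in the next operation). MnO2 in CH2Cl2 should oxidise this benzylic, propargylic alcohol to 1-[6-methoxy-2,4-bis(methoxymethoxy)-3-methylphenyl]tetratriacont-2-yn-1-one F5. Dilute HCl in MeOH/THF at rt removes both acetals to give ynone 14, and Et2NH in EtOH should take it through enaminone 15 to chromone 16, where the route is rejoined before step 9.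

2. Step 4. A second iodination at the remaining, still activated ring position, or oxidative degradation of the electron-rich resorcinol, may erode the mono-iodide. The fallback sets out from 4 and fixes the stoichiometry by metalation instead of electrophilic substitution. Lithiation of 4 (n-BuLi, TMEDA, THF, 0 °C) gives the same aryllithium, [6-methoxy-2,4-bis(methoxymethoxy)-3-methylphenyl]lithium F1, as in the fallback for step 8. A quench with I2 at −78 °C should give 2-iodo-1-methoxy-3,5-bis(methoxymethoxy)-4-methylbenzene F6. Acetal cleavage with dilute HCl in MeOH at rt then gives 6, where the route is rejoined before step 8 (steps 3 and 4 are bypassed).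

3. Step 6. The C30 iodide may crystallise from THF at low temperature, so that alkylation is slow, and on warming the lithiated silylpropyne may decompose or react at its allenic terminus. The fallback sets out from 8 and joins a propyne unit through its sp carbon instead. Alkylation of 1-propynyllithium (CH3C≡CLi, THF/DMPU, 0 °C to rt) by 8 should give tritriacont-2-yne F7. An alkyne zipper isomerisation with KNH(CH2)3NH2 (from KH and 1,3-diaminopropane, rt to 50 °C), driven by irreversible deprotonation of the terminal alkyne, should then move the triple bond by one position to give 12, where the route is rejoined before step 8 (compounds 9 to 11 and step 7 are bypassed).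

**Further compounds**

F1 | step 8 | [6-methoxy-2,4-bis(methoxymethoxy)-3-methylphenyl]lithium | [Li]c1c(OC)cc(OCOC)c(C)c1OCOC
F2 | step 8 | 6-methoxy-2,4-bis(methoxymethoxy)-3-methylbenzaldehyde | O=Cc1c(OC)cc(OCOC)c(C)c1OCOC
F3 | step 8 | (tritriacont-1-yn-1-yl)lithium | [Li]C#CCCCCCCCCCCCCCCCCCCCCCCCCCCCCCCC
F4 | step 8 | 1-[6-methoxy-2,4-bis(methoxymethoxy)-3-methylphenyl]tetratriacont-2-yn-1-ol (racemate) | CCCCCCCCCCCCCCCCCCCCCCCCCCCCCCCC#CC(O)c1c(OC)cc(OCOC)c(C)c1OCOC
F5 | step 8 | 1-[6-methoxy-2,4-bis(methoxymethoxy)-3-methylphenyl]tetratriacont-2-yn-1-one | CCCCCCCCCCCCCCCCCCCCCCCCCCCCCCCC#CC(=O)c1c(OC)cc(OCOC)c(C)c1OCOC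
F6 | step 4 | 2-iodo-1-methoxy-3,5-bis(methoxymethoxy)-4-methylbenzene | COCOc1cc(OC)c(I)c(OCOC)c1C
F7 | step 6 | tritriacont-2-yne | CC#CCCCCCCCCCCCCCCCCCCCCCCCCCCCCCC
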